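The flavanone is cut at the two adjacent bonds that tie ring C to ring A, O1–C8a and C4–C4a, so ring A arrives as a C4a–C8a aryne and C2–C3–C4 as an enantiopure β-oxy ester. The feature exploited is the C5 oxygen beside C4a: it polarises the aryne, sends the alkoxide oxygen to C8a and stabilises the C4a carbanion, which then acylates itself on the ester. One fluoride-triggered operation thus forms both bonds and ring C without touching C2. The aryne precursor is an ortho-silylaryl triflate carrying 5-OMOM, 6-prenyl and 7-OMe; its partner is the O-SiMe3 ether of the (S)-hydroxy ester, so that no O–H proton is present.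

Key step: step 12

Remark: flavanone locants (O1, C2–C4, C4a, C5–C8, C8a) are used for the corresponding atoms of all intermediates; commercial 3-chloro-3-methylbut-1-yne (7) is taken as the C5 unit for the prenyl group.

Step 1
Reactants: 1 5-methoxyresorcinol
Product: 2 2-iodo-5-methoxybenzene-1,3-diol
Conditions: I2 (1.0 equiv), NaHCO3 (1.1 equiv), THF/H2O (1:1), 0 °C
Reagents that add atoms: iodine, [I][I]
Why: Electrophilic aromatic iodination of resorcinols in aqueous bicarbonate is known to favour the carbon between the two hydroxyl groups, which marks the future C4a with a halogen that exchanges with lithium faster than bromine does.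

Step 2
Reactants: 2 2-iodo-5-methoxybenzene-1,3-diol
Product: 3 2-iodo-5-methoxy-1,3-bis(trimethylsilyloxy)benzene
Conditions: (Me3Si)2NH (1.2 equiv), THF, 70 °C; volatiles removed in vacuo
Reagents that add atoms: hexamethyldisilazane, C[Si](C)(C)N[Si](C)(C)C
Why: O-Silylation of phenols with hexamethyldisilazane is clean, gives only ammonia as by-product and places on oxygen the silyl group that will migrate to carbon.

Step 3
Reactants: 3 2-iodo-5-methoxy-1,3-bis(trimethylsilyloxy)benzene
Product: 6 3-hydroxy-5-methoxy-2-(trimethylsilyl)phenyl trifluoromethanesulfonate, via lithium phenoxide 4 (not isolated), via silyl ether triflate 5 (not isolated)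
Conditions: n-BuLi (1.05 equiv), THF, −100 °C; Tf2O (1.1 equiv), −100 to −78 °C; then MeOH, citric acid (cat.), 0 °C
Reagents that add atoms: trifluoromethanesulfonic anhydride, O=S(=O)(OS(=O)(=O)C(F)(F)F)C(F)(F)F
Why: Iodine–lithium exchange followed by a fast 1,3 O-to-C silyl shift (retro-Brook rearrangement) frees exactly one phenoxide, so Tf2O should triflate only that oxygen and methanolysis of the remaining aryl silyl ether leaves the two ring oxygens differentiated, as in the standard preparation of ortho-silylaryl triflates.

Step 4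
Reactants: 6 3-hydroxy-5-methoxy-2-(trimethylsilyl)phenyl trifluoromethanesulfonate; 7 3-chloro-3-methylbut-1-yne
Product: 8 5-methoxy-3-[(2-methylbut-3-yn-2-yl)oxy]-2-(trimethylsilyl)phenyl trifluoromethanesulfonate
Conditions: 7 (1.5 equiv), DBU (1.5 equiv), CuCl2·2H2O (1 mol %), MeCN, 0 °C
Reagents that add atoms: none
Why: Copper-catalysed propargylic substitution through a copper allenylidene etherifies phenols with tertiary propargylic chlorides under mild amine-base conditions that contain no fluoride and should leave the silyl triflate intact.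

Step 5
Reactants: 8 5-methoxy-3-[(2-methylbut-3-yn-2-yl)oxy]-2-(trimethylsilyl)phenyl trifluoromethanesulfonate
Product: 9 5-methoxy-3-[(2-methylbut-3-en-2-yl)oxy]-2-(trimethylsilyl)phenyl trifluoromethanesulfonate
Conditions: H2 (1 atm), Pd/CaCO3 poisoned with Pb(OAc)2 (Lindlar catalyst), quinoline, EtOAc, rt
Reagents that add atoms: none
Why: Lindlar semihydrogenation stops at the alkene and should give the 1,1-dimethylallyl ether without touching the aryl triflate or the C–Si bond.

Step 6
Reactants: 9 5-methoxy-3-[(2-methylbut-3-en-2-yl)oxy]-2-(trimethylsilyl)phenyl trifluoromethanesulfonate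
Product: 10 3-hydroxy-5-methoxy-4-(3-methylbut-2-en-1-yl)-2-(trimethylsilyl)phenyl trifluoromethanesulfonate
Conditions: PhNEt2, 130 °C
Reagents that add atoms: none
Why: The aromatic Claisen rearrangement ([3,3]-sigmatropic shift, then enolisation) should move the tertiary allyl group with allylic transposition to the only unsubstituted ortho carbon (future C6), where it arrives as a prenyl group, the other ortho carbon being blocked by SiMe3.

Step 7
Reactants: 10 3-hydroxy-5-methoxy-4-(3-methylbut-2-en-1-yl)-2-(trimethylsilyl)phenyl trifluoromethanesulfonate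
Product: 11 5-methoxy-3-(methoxymethoxy)-4-(3-methylbut-2-en-1-yl)-2-(trimethylsilyl)phenyl trifluoromethanesulfonate
Conditions: MOMCl (2 equiv), i-Pr2NEt (3 equiv), CH2Cl2, 0 to 40 °C
Reagents that add atoms: chloromethyl methyl ether, COCCl
Why: Williamson-type O-alkylation with MOMCl and a hindered amine protects the future C5 oxygen as an acetal that survives fluoride, without any nucleophile able to attack silicon.

Step 8
Reactants: 12 4'-hydroxyacetophenone
Product: 13 1-[4-(methoxymethoxy)phenyl]ethan-1-one
Conditions: MOMCl (1.2 equiv), i-Pr2NEt (1.5 equiv), CH2Cl2, 0 °C to rt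
Reagents that add atoms: chloromethyl methyl ether, COCCl
Why: Williamson-type O-alkylation masks the phenol, which would otherwise add to the aryne in step 12, with the same group used on ring A so that one final operation frees both.

Step 9
Reactants: 13 1-[4-(methoxymethoxy)phenyl]ethan-1-one; 14 dimethyl carbonate
Product: 15 methyl 3-[4-(methoxymethoxy)phenyl]-3-oxopropanoate
Conditions: NaH (2.2 equiv), 14 (3 equiv), THF, 65 °C; AcOH quench
Reagents that add atoms: none
Why: The crossed Claisen condensation of the ketone enolate with dimethyl carbonate is driven to completion by deprotonation of the β-keto ester as it forms.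

Step 10
Reactants: 15 methyl 3-[4-(methoxymethoxy)phenyl]-3-oxopropanoate
Product: 16 methyl (S)-3-hydroxy-3-[4-(methoxymethoxy)phenyl]propanoate
Conditions: RuCl(p-cymene)[(S,S)-TsDPEN] (1 mol %), HCO2H/Et3N (5:2), 30 °C
Reagents that add atoms: none
Why: Noyori–Ikariya asymmetric transfer hydrogenation delivers hydride through the six-membered transition state organised by the CH/π contact between the aryl group and the cymene ligand, which with the (S,S)-diamine gives the (S)-carbinol of aryl ketones, so the catalyst sets the future C2 stereocentre under buffered conditions that spare the MOM ether.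

Step 11
Reactants: 16 methyl (S)-3-hydroxy-3-[4-(methoxymethoxy)phenyl]propanoate
Product: 17 methyl (S)-3-[4-(methoxymethoxy)phenyl]-3-[(trimethylsilyl)oxy]propanoate
Conditions: Me3SiCl (1.2 equiv), Et3N (1.5 equiv), CH2Cl2, 0 °C; pentane, filtration, evaporation
Reagents that add atoms: chlorotrimethylsilane, C[Si](C)(C)Cl
Why: Silylation of a secondary alcohol with Me3SiCl and triethylamine is routine, leaves ester, acetal and stereocentre untouched, and turns the hydroxyl into a group that fluoride converts into the alkoxide without releasing a proton.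

Step 12
Reactants: 11 5-methoxy-3-(methoxymethoxy)-4-(3-methylbut-2-en-1-yl)-2-(trimethylsilyl)phenyl trifluoromethanesulfonate; 17 methyl (S)-3-[4-(methoxymethoxy)phenyl]-3-[(trimethylsilyl)oxy]propanoate
Product: 20 (S)-7-methoxy-5-(methoxymethoxy)-2-[4-(methoxymethoxy)phenyl]-6-(3-methylbut-2-en-1-yl)chroman-4-one, via cesium alkoxide 18 (not isolated), via aryne 19 (not isolated)
Conditions: CsF (2 equiv, dried), THF, 60 °C; solution of 11 and 17 (1.3 equiv) added over 6 h, final 0.02 M
Reagents that add atoms: none
Why: Proposed new method: fluoride removes SiMe3 from C4a of 11 and triflate leaves C8a to give aryne 19, while fluoride, and later the methoxide expelled on ring closure, desilylates 17 to alkoxide 18; 18 adds to C8a, and the C4a carbanion so formed attacks the ester carbonyl and expels methoxide, so that O1–C8a and C4–C4a are made in one cascade. The closest known reaction type is the fluoride-triggered annulation of arynes with salicylate esters to xanthones (phenoxide O-arylation, then acylation of the aryl anion), which has not been extended to aliphatic β-oxy esters. Ring C closes by 6-exo-trig acyl substitution at the ester carbon. No stereocentre is created: the C2–O bond is never broken, so the (S) configuration fixed in step 10 should be carried over unchanged. Attack at C8a is secured by the C5 OMOM group, whose inductive pull makes C8a the electrophilic aryne terminus and stabilises charge at C4a, and by the lower hindrance beside C8–H. Acylation must outrun protonation of the C4a carbanion, which is why the hydroxyl enters as its silyl ether in dry THF at high dilution, the expelled methoxide being taken up by silicon as MeOSiMe3.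

Step 13
Reactants: 20 (S)-7-methoxy-5-(methoxymethoxy)-2-[4-(methoxymethoxy)phenyl]-6-(3-methylbut-2-en-1-yl)chroman-4-one
Product: 21 (S)-5-hydroxy-2-(4-hydroxyphenyl)-7-methoxy-6-(3-methylbut-2-en-1-yl)chroman-4-one
Conditions: HCl (3 M aq.), MeOH, 40 °C
Reagents that add atoms: none
Why: Acid-catalysed acetal exchange with methanol should remove both MOM ethers (the one peri to the carbonyl first) under conditions mild enough for the prenyl group and for C2, which has no base-type ring-opening pathway in acid.

Compound list
1 | 5-methoxyresorcinol (5-methoxybenzene-1,3-diol) | COc1cc(O)cc(O)c1 | starting material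
2 | 2-iodo-5-methoxybenzene-1,3-diol | Ic1c(O)cc(OC)cc1O | intermediate
3 | 2-iodo-5-methoxy-1,3-bis(trimethylsilyloxy)benzene | Ic1c(O[Si](C)(C)C)cc(OC)cc1O[Si](C)(C)C | intermediate
4 | lithium 5-methoxy-2-(trimethylsilyl)-3-(trimethylsilyloxy)phenolate | [Li+].[O-]c1cc(OC)cc(O[Si](C)(C)C)c1[Si](C)(C)C | intermediate (not isolated)
5 | 5-methoxy-2-(trimethylsilyl)-3-(trimethylsilyloxy)phenyl trifluoromethanesulfonate | COc1cc(OS(=O)(=O)C(F)(F)F)c([Si](C)(C)C)c(O[Si](C)(C)C)c1 | intermediate (not isolated)
6 | 3-hydroxy-5-methoxy-2-(trimethylsilyl)phenyl trifluoromethanesulfonate | COc1cc(OS(=O)(=O)C(F)(F)F)c([Si](C)(C)C)c(O)c1 | intermediate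
7 | 3-chloro-3-methylbut-1-yne | CC(C)(Cl)C#C | starting material
8 | 5-methoxy-3-[(2-methylbut-3-yn-2-yl)oxy]-2-(trimethylsilyl)phenyl trifluoromethanesulfonate | COc1cc(OS(=O)(=O)C(F)(F)F)c([Si](C)(C)C)c(OC(C)(C)C#C)c1 | intermediate
9 | 5-methoxy-3-[(2-methylbut-3-en-2-yl)oxy]-2-(trimethylsilyl)phenyl trifluoromethanesulfonate | COc1cc(OS(=O)(=O)C(F)(F)F)c([Si](C)(C)C)c(OC(C)(C)C=C)c1 | intermediate
10 | 3-hydroxy-5-methoxy-4-(3-methylbut-2-en-1-yl)-2-(trimethylsilyl)phenyl trifluoromethanesulfonate | COc1cc(OS(=O)(=O)C(F)(F)F)c([Si](C)(C)C)c(O)c1CC=C(C)C | intermediate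
11 | 5-methoxy-3-(methoxymethoxy)-4-(3-methylbut-2-en-1-yl)-2-(trimethylsilyl)phenyl trifluoromethanesulfonate | COc1cc(OS(=O)(=O)C(F)(F)F)c([Si](C)(C)C)c(OCOC)c1CC=C(C)C | intermediate
12 | 4'-hydroxyacetophenone | CC(=O)c1ccc(O)cc1 | starting material
13 | 1-[4-(methoxymethoxy)phenyl]ethan-1-one | CC(=O)c1ccc(OCOC)cc1 | intermediate
14 | dimethyl carbonate | COC(=O)OC | starting material
15 | methyl 3-[4-(methoxymethoxy)phenyl]-3-oxopropanoate | COC(=O)CC(=O)c1ccc(OCOC)cc1 | intermediate
16 | methyl (S)-3-hydroxy-3-[4-(methoxymethoxy)phenyl]propanoate | COC(=O)C[C@@H](c1ccc(OCOC)cc1)O | intermediate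
17 | methyl (S)-3-[4-(methoxymethoxy)phenyl]-3-[(trimethylsilyl)oxy]propanoate | COC(=O)C[C@@H](c1ccc(OCOC)cc1)O[Si](C)(C)C | intermediate
18 | cesium (S)-3-methoxy-1-[4-(methoxymethoxy)phenyl]-3-oxopropan-1-olate | COC(=O)C[C@@H](c1ccc(OCOC)cc1)[O-].[Cs+] | intermediate (not isolated)
19 | 5-methoxy-3-(methoxymethoxy)-4-(3-methylbut-2-en-1-yl)-1,2-didehydrobenzene (the C4a–C8a aryne) | COC1=CC#CC(OCOC)=C1CC=C(C)C | intermediate (not isolated)
20 | (S)-7-methoxy-5-(methoxymethoxy)-2-[4-(methoxymethoxy)phenyl]-6-(3-methylbut-2-en-1-yl)chroman-4-one | COc1cc2c(c(OCOC)c1CC=C(C)C)C(=O)C[C@@H](c1ccc(OCOC)cc1)O2 | intermediate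
21 | (S)-5-hydroxy-2-(4-hydroxyphenyl)-7-methoxy-6-(3-methylbut-2-en-1-yl)chroman-4-one | COc1cc2c(c(O)c1CC=C(C)C)C(=O)C[C@@H](c1ccc(O)cc1)O2 | target

Total step count: 13
Longest linear sequence: 9 steps (steps 1 to 7, then 12 and 13)

Steps most likely to fail

Step 12 (key step). Three processes may defeat it:
- The C4a carbanion may be quenched by internal proton transfer from C3–H, after which the ester enolate expels the aryloxide.
- The free alkoxide may fragment by retro-aldol reaction or transesterify before it meets the aryne.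
- Base may open ring C of the product and erode the configuration at C2.

The fallback uses known chemistry, sets out from 11 and comes back at 20. Compound 11 is heated with acetic acid and CsF in THF at 125 °C in a sealed tube. This is the established insertion of an aryne into the C–O bond of a carboxylic acid: the carboxylate adds at C8a, C4a closes on the carbonyl, and the four-membered ring opens. It should give 1-[2-hydroxy-4-methoxy-6-(methoxymethoxy)-5-(3-methylbut-2-en-1-yl)phenyl]ethan-1-one F1. Claisen–Schmidt condensation of F1 with commercial 4-(methoxymethoxy)benzaldehyde (KOH, EtOH) gives (E)-1-[2-hydroxy-4-methoxy-6-(methoxymethoxy)-5-(3-methylbut-2-en-1-yl)phenyl]-3-[4-(methoxymethoxy)phenyl]prop-2-en-1-one F2. Oxa-Michael ring closure (NaOAc, EtOH, reflux) gives racemic 7-methoxy-5-(methoxymethoxy)-2-[4-(methoxymethoxy)phenyl]-6-(3-methylbut-2-en-1-yl)chroman-4-one F3. Compound 20 is then separated from F3 by preparative HPLC on a chiral stationary phase.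

Step 1. Iodination may take place between OH and OMe instead of between the two hydroxyl groups, or run on to a di-iodide, and the isomers may be hard to separate. The fallback sets out from 1 and comes back at 2. MOMCl and i-Pr2NEt convert 1 into 1-methoxy-3,5-bis(methoxymethoxy)benzene F4. Directed ortho-lithiation between the two acetal oxygens (n-BuLi, THF, 0 °C) and quenching with I2 gives 2-iodo-5-methoxy-1,3-bis(methoxymethoxy)benzene F5. HCl in MeOH at room temperature then removes both MOM groups and gives 2.

Step 4. Etherification may stall at the phenol crowded by the neighbouring SiMe3 group, or the tertiary chloride may be lost by elimination to the enyne. The fallback sets out from 6 and comes back at 11. Allyl bromide and K2CO3 in acetone give 3-(allyloxy)-5-methoxy-2-(trimethylsilyl)phenyl trifluoromethanesulfonate F6. Aromatic Claisen rearrangement (PhNEt2, 180 °C) gives 4-allyl-3-hydroxy-5-methoxy-2-(trimethylsilyl)phenyl trifluoromethanesulfonate F7. MOMCl and i-Pr2NEt give 4-allyl-5-methoxy-3-(methoxymethoxy)-2-(trimethylsilyl)phenyl trifluoromethanesulfonate F8. Olefin cross-metathesis with 2-methylbut-2-ene and the second-generation Grubbs catalyst RuCl2(=CHPh)(H2IMes)(PCy3) in CH2Cl2 at 40 °C turns allyl into prenyl and gives 11.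

Further compounds
F1 | step 12 | 1-[2-hydroxy-4-methoxy-6-(methoxymethoxy)-5-(3-methylbut-2-en-1-yl)phenyl]ethan-1-one | COc1cc(O)c(C(C)=O)c(OCOC)c1CC=C(C)C
F2 | step 12 | (E)-1-[2-hydroxy-4-methoxy-6-(methoxymethoxy)-5-(3-methylbut-2-en-1-yl)phenyl]-3-[4-(methoxymethoxy)phenyl]prop-2-en-1-one | COc1cc(O)c(C(=O)/C=C/c2ccc(OCOC)cc2)c(OCOC)c1CC=C(C)C
F3 | step 12 | racemic 7-methoxy-5-(methoxymethoxy)-2-[4-(methoxymethoxy)phenyl]-6-(3-methylbut-2-en-1-yl)chroman-4-one | COc1cc2c(c(OCOC)c1CC=C(C)C)C(=O)CC(c1ccc(OCOC)cc1)O2
F4 | step 1 | 1-methoxy-3,5-bis(methoxymethoxy)benzene | COCOc1cc(OC)cc(OCOC)c1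
F5 | step 1 | 2-iodo-5-methoxy-1,3-bis(methoxymethoxy)benzene | Ic1c(OCOC)cc(OC)cc1OCOC
F6 | step 4 | 3-(allyloxy)-5-methoxy-2-(trimethylsilyl)phenyl trifluoromethanesulfonate | COc1cc(OS(=O)(=O)C(F)(F)F)c([Si](C)(C)C)c(OCC=C)c1
F7 | step 4 | 4-allyl-3-hydroxy-5-methoxy-2-(trimethylsilyl)phenyl trifluoromethanesulfonate | COc1cc(OS(=O)(=O)C(F)(F)F)c([Si](C)(C)C)c(O)c1CC=C
F8 | step 4 | 4-allyl-5-methoxy-3-(methoxymethoxy)-2-(trimethylsilyl)phenyl trifluoromethanesulfonate | COc1cc(OS(=O)(=O)C(F)(F)F)c([Si](C)(C)C)c(OCOC)c1CC=C
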